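In a closed, stirred vessel at constant volume and temperature, you hold E with G, [E] at 0.40 M and [G] at 0.720 M, and D appears.

all flasks: E 0.40 M
- north: G 0.72 M; the very flask that is asked about, followed so far
- flask: G 0.720 M; time 8.0 d

north run (percent of the E charged): time / h: D / % = 8.00: 24.4; 15.0: 35.2; 25.0: 41.0; 30.0: 43.5

(scatter of a reading: 1 percentage point)



1. time, not beyond 8.0 d, at which the flask holds most D
2. the amount of D, in percent of the E charged, at that time
3. earliest time at which at least nineteen twentieths of that best amount are there, in d
4. latest time at which they still are, in d

Draw the curve from the readings. Those at 15.0 h and 30.0 h cut the north run into two equal spans: D gains 35.2% in the first and 8.3 percentage points in the second, a ratio of 0.236. If every further span repeats that ratio, the gains form a geometric series, the shape of a pseudo-first-order rise, and their sum is the first gain over one minus the ratio. Call this sum the geometric level, the height the rise is heading for: 46.1%, read with the scatter of 1 point.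

The same ratio gives the time constant, the span over the logarithm of the inverse ratio: 10.4 h. So the slope at the start is the level over that constant, 0.0443 h⁻¹ as a fraction of the E charged. The knee lies at the time constant, where the curve stands at 29.1%. At 8.00 h the curve gives 24.7%, beside the reading of 24.4%, which took no part in the reckoning. The curve reaches 95.0% of the level at the time constant times ln 20, which is 1.30 d, just past the last reading. The readings end below the level and show no turn. My own reckoning is therefore a top near the level and an opening at that time, with the peak time and the closing left unread.

The forecast puts the peak at 47% at 2.5 d, holding from 1.4 d to 5 d, higher than my level and opening later than my time, and it grants: “The data cannot tell a true plateau from a slow maximum.”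

The flask gives 44.5% at 1.64 d, with the window open from 1.10 d to 2.41 d.

    D → J (k = 0.0140 h⁻¹)
    E + G ⇌ X (K = 1.30 L mol⁻¹, k = 0.0170 L mol⁻¹ h⁻¹)
    E → D (k = 0.0380 h⁻¹)
    E ⇌ L (K = 1.40, k = 0.0170 h⁻¹)
    L → D (k = 0.0140 h⁻¹)

Set 95.0% of that peak on your curve and it falls at 1.08 d, beside the flask's 1.10 d. The peak lies 1.6 points under the level, and the reaction of D to J is the largest single effect on its height: with that reaction taken away, the flask climbs to 93.9% against 44.5%. The neighbour with [G] at 0.18 M peaks at 1.06 of the level, against 0.965 for this flask, and at 8.00 d it holds 13.0% D beside 84.6% J.

Readings and results were computed from invented constants.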